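I began from what a first-order loss holds constant: the share of G that goes each hour, however much G stands in the flask.

| flask | L | Z | G | time |
|---|---|---|---|---|
| birch | 0.100 M | 2.00 × 10⁻⁴ M |  |  |
| cedar | 0.0600 M | 2.00 × 10⁻⁴ M |  |  |
| larch | 0.100 M | 3.00 × 10⁻⁴ M |  |  |
| oak | 0.150 M | 2.00 × 10⁻⁴ M |  |  |
| maple | 0.100 M | 2.00 × 10⁻⁴ M | 0.0300 M | 8.6 h |

| run | time / h | [G] / M |
|---|---|---|
| birch run | 0.38 | 0.0047 |
| birch run | 1.2 | 0.0163 |
| birch run | 2.2 | 0.0293 |
| birch run | 3.5 | 0.0435 |
| birch run | 5.0 | 0.0558 |
| birch run | 6.7 | 0.0663 |
| birch run | 8.6 | 0.0701 |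
| cedar run | 0.38 | 0.0050 |
| cedar run | 1.2 | 0.0143 |
| cedar run | 2.2 | 0.0236 |
| cedar run | 3.5 | 0.0336 |
| cedar run | 5.0 | 0.0405 |
| cedar run | 6.7 | 0.0452 |
| cedar run | 8.6 | 0.0451 |
| larch run | 0.38 | 0.0112 |
| larch run | 1.2 | 0.0352 |
| larch run | 2.2 | 0.0596 |
| larch run | 3.5 | 0.0780 |
| larch run | 5.0 | 0.0835 |
| larch run | 6.7 | 0.0826 |
| larch run | 8.6 | 0.0782 |
| oak run | 0.38 | 0.0057 |
| oak run | 1.2 | 0.0172 |
| oak run | 2.2 | 0.0300 |
| oak run | 3.5 | 0.0472 |
| oak run | 5.0 | 0.0636 |
| oak run | 6.7 | 0.0783 |
| oak run | 8.6 | 0.0904 |

(scatter of a reading: 5 × 10⁻⁴ M)

- Overall: L -> G, with Z as catalyst.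
- Constant volume, constant temperature.
- Readings of a species count what is bound in complexes too.
- An order is taken over about fifteen percent of the charge, up and down.
- A share of G counts the G that was charged too.

- the exponent of [L] in the starting rate at the charge of the birch run (at the point where two percent of the L have become G) (one fixed amount of G, the same in the runs compared)
- the exponent of [Z] in the starting rate at the charge of the birch run (at the point where two percent of the L have become G)
- G in the maple run at 8.6 h, as a share of the L charged

The larch readings crest at 0.0835 M at 5.0 h and then fall, to 0.0782 M at 8.6 h. A crest is the crossing at which making equals loss, with making still running, so the larch tail may hold some making; as an approximation I neglected it and read the tail as loss. The logarithm of its last two readings, over the hours between them, gave the share of G lost per hour, my loss constant (a first-order rate constant): 0.0288 /h.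

For maple I assumed that making takes no notice of G, so that maple is birch plus whatever remains of the charged G. That gives two extremes. If every charged G stays, the birch reading at the asked time plus the charge comes to 100% of the L charged. If none stays, the birch reading gives 70.1%. The loss constant places maple between them: over 8.6 h, 78.1% of the charged G remains, so my figure was 93.5%.

The forecast gave 0.15 in L, 2 in Z and 88% for maple, which is below my figure. Of the late sag it said: “Late rates also sag modestly, through product inhibition or catalyst decay; I can't separate these”.

The flask gave orders of 0.11 in L and 2.0 in Z, and 94.2% for maple.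

    Z + L ⇌ ZL, settled at all times (8.320 /M)
    ZL + Z → G + 2 Z (1.408 × 10⁶ /M/h)
    G → Wa (0.02693 /h)
    2 L → Ju (0.2725 /M/h)

Maple ended 6.2 percentage points above the forecast. It stands below the charge-plus-making total because G turns into Wa: the simulated maple run without that step reaches 111%. The loss constant reckons that gap from maple's own G. Multiplied by the hours and by the mean of the starting and final shares, it gives 15 points, and the simulated pair of runs shows 17 points.

The earlier runs and the new flask are calculated for substances that don't exist; scatter was added.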